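## Analysis of the target

Target 23 is a halogenated spiro[5.5]undecane diol of the chamigrane type. Ring A is numbered C1 (carrying the exocyclic methylene), C2, C3 (OH), C4 (Br), C5 (gem-dimethyl) and C6 (spiro). Ring B is numbered C6, C7, C8, C9 (methyl, OH), C10 (Cl) and C11.

There are five stereocentres: C3 (R), C4 (S), C6 (S), C9 (R) and C10 (S). On ring A the hydroxyl and bromine are cis. On ring B the C9 hydroxyl and C10 chlorine are cis (methyl trans to chlorine), and both lie on the face of ring B that carries C5. Seen from ring A, C11 lies on the face of the hydroxyl and bromine.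

C6 is a quaternary spiro carbon bonded to a second fully substituted carbon (C5). It is stereogenic only because ring B is unsymmetrical, so its configuration must be tied to C9/C10 across ring B and to C3/C4 across ring A.

The sensitive groups are the cis bromohydrin and the chlorohydrin (base-induced rearrangement or elimination), the exocyclic methylene beside a quaternary carbon (acid moves it into the ring), and the secondary bromide at a neopentyl position (not accessible by substitution).

The difficulties are the C5–C6 bond, a methylene next to the spiro centre that would be hard to make by olefinating a flanked ketone, and two secondary halides of defined configuration.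

The strategy rests on C1(=CH2)–C2–C3(OH) of ring A. This is a 3-methylenecyclohexanol, the retron of a type 2 carbonyl-ene reaction between an isopropenyl group on C6 and an aldehyde at C3.

## Retrosynthetic reasoning

**23 to 22.** Only the O–Si bond at C9 is cut. The tertiary alcohol is masked so that the Lewis acid of the ring closure meets a single basic oxygen, the aldehyde.

**22 to 21 (C2–C3).** Ring A is opened at C2–C3, with the hydroxyl hydrogen returned to the methylene carbon. This gives bromoaldehyde 21, in which C6 carries an isopropenyl group and the chain C5–C4(Br)–C3HO. The cut is made here because it is the least hindered edge of ring A, remote from C5 and C6, and because the ene shift creates the methylene without any olefination beside the spiro carbon. Bromine is already on C4, so the new C3 centre is set against a neighbouring stereocentre. The forward reaction must close the ring, place oxygen cis to bromine and keep the double bond exocyclic.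

**21 to 20 (C4–Br).** The C4–Br bond is cut. Aldehyde 20 has a single α-position, and an enamine catalyst can deliver bromine to one face. The halogen is introduced immediately before the closure, so the labile α-bromoaldehyde is not carried through other steps.

**20 to 18.** These are changes of oxidation level and protection: aldehyde 20 from ester 19 by partial reduction, and silyl ether 19 from alcohol 18.

**18 to 17 (C9–CH3).** The methyl group is removed from C9 to give α-chloroketone 17. A cis chlorohydrin cannot come from epoxide opening, which gives the trans isomer. A methyl nucleophile adding to the ketone beside the chlorine gives it directly.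

**17 to 14 (C10–Cl, C9=O).** The chlorine and the C9 oxygen are traced back to the ring alkene C10=C11 of ester 14. Chloroketone 17 comes from silyl enol ether 16, 16 from enone 15 by conjugate hydrosilylation, and 15 from 14 by allylic oxidation at C9. The detour through the enone is deliberate. A saturated C9 ketone would have two nearly equivalent α-positions (C8 and C10), whereas the enone fixes the enol double bond at C9=C10.

**14 to 10 (C3–C4).** The C3–C4 bond is cut by a one-carbon homologation through diazoketone 12. The step that makes C5–C6 delivers C4 as a carboxyl carbon, so C3 has to be added afterwards.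

**10 to 7 (C5–C6).** The bond between the two fully substituted carbons is cut in a [3,3] sense, giving allylic isobutyrate 7. A sigmatropic shift tolerates this congestion. In a cyclohexenyl ester it must be suprafacial, so the configuration of the carbinol carbon (the future C10) is transferred completely to C6.

**7 to 1, 2 and 6.** Ester 7 comes from alcohol 5 and acid chloride 6. Alcohol 5 comes from dienone 4 by enantioselective reduction. Dienone 4 comes from vinylogous ester 1 and Grignard reagent 2 by addition with carbonyl transposition.

## Alternatives that were turned down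

**Alternative 1:** Ring B is cut at C9–C10 in an aldol sense.
- Forward step: the achiral dialdehyde A1, with two propanal arms on C6, is treated with a chiral secondary amine. The enamine of one arm adds through C10 to the formyl carbon C9 of the other. This closes ring B as the trans hydroxy aldehyde A2 and makes C6 a stereocentre.
- For: one catalytic step from a symmetrical precursor builds ring B and three stereocentres, C6 included, with no chirality relay. On this point it is stronger than the chosen route, which needs a reduction, an acylation and a rearrangement to set C6.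
- Against: A2 has a formyl group where chlorine belongs and a secondary carbinol where the tertiary one belongs. The extra carbon must be excised by a decarboxylative halogenation whose radical does not retain the C10 configuration, and C9 must be oxidized and set again. Two of the three new centres are therefore discarded. The 1,1-dimethylallyl group must later be oxidized at its terminus in the presence of the isopropenyl group.
- Comparison: the chosen strategy keeps every carbon it introduces and places chlorine directly at C10 under thermodynamic control.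

**Alternative 2:** Ring A is cut at C5–C6 as a cation–olefin closure.
- Forward step: bromochloride A3 ionizes at the tertiary C5 in a fluorinated alcohol, assisted by the neighbouring bromine. The ring carbon C6 of the cyclohexylidene allylsilane attacks C5, and loss of silicon leaves the C1 methylene in spiro bromide A4.
- For: bromine enters at an acyclic stage by a stereodefined dihalogenation and never sits beside an enolizable carbonyl. C3 and C4 are fixed before the ring forms, and the allylsilane fixes the alkene position. For the C3/C4 pair this is stronger than the chosen route, which depends on a labile α-bromoaldehyde and a diastereoselective closure.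
- Against: the most congested bond of the molecule is made by a cationic process between a tertiary centre and a tetrasubstituted alkene carbon, where elimination and solvent capture compete. Ring B of A4 is symmetrical, so C6 is not yet stereogenic. C9 and C10 would then have to be placed on one of two α-positions that differ only in their relation to the distant C3 and C4.
- Comparison: the chosen strategy makes C5–C6 by a sigmatropic shift and fixes C6 absolutely before ring B is functionalized.

**Alternative 3:** Ring B is cut at C6–C11 as a radical closure.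
- Forward step: (R)-linalool A5 supplies C9 with its methyl group, oxygen and vinyl group and is elaborated to the tertiary α-chloroketone A6. CuCl with a tripodal pyridylamine ligand abstracts the chlorine, the C6 radical adds to the terminal C11, and the C10 radical takes chlorine back from divalent copper to give A7.
- For: chlorine arrives in the ring-forming step, C9 comes from the chiral pool without an asymmetric reaction, and ring B, C6 and C10 are made in one redox-neutral operation. In step economy for ring B this beats the five steps used in the chosen route.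
- Against: the six-membered closure competes with the five-membered one. The C6 configuration rests on 1,4-induction from C9. Chlorine transfer to the C10 radical has no strong bias toward the face cis to oxygen. A6 is itself a hindered tertiary chloride that is hard to prepare. A7 carries an acetyl group that must be methylenated between two fully substituted carbons, and a vinyl group that must be oxidized at its terminus beside the isopropenyl group.
- Comparison: the chosen strategy offers complete chirality transfer to C6, an equilibrated C10 centre and a chlorine-directed methyl addition at C9.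

Key step: step 14

Remark on the chemistry: carbons keep the numbers C1–C11 defined in the analysis in all intermediates. The facial sense of the two chiral catalysts (steps 2 and 13) is assigned from the usual steric models; both catalysts exist in either enantiomeric form, so the assignment does not limit the route.

## Route

**Step 1**
Reactants: 1 3-ethoxycyclohex-2-en-1-one; 2 isopropenylmagnesium bromide
Product: 4 3-(prop-1-en-2-yl)cyclohex-2-en-1-one, via bromomagnesium alkoxide 3 (not isolated)
Conditions: THF, 0 °C to rt; then 1 M HCl, 0 °C to rt
Reagents that add atoms: water, O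
Why: Stork–Danheiser sequence: 1,2-addition of the vinyl Grignard reagent to the vinylogous ester, then acid-induced hydrolysis and loss of the tertiary hydroxyl transpose the carbonyl group; no stereocentre is formed.

**Step 2**
Reactants: 4 3-(prop-1-en-2-yl)cyclohex-2-en-1-one
Product: 5 (1R)-3-(prop-1-en-2-yl)cyclohex-2-en-1-ol
Conditions: (S)-2-methyl-CBS-oxazaborolidine (20 mol%), catecholborane, toluene, −78 °C; then MeOH, aq. NaOH
Reagents that add atoms: none
Why: Corey–Bakshi–Shibata reduction in the catecholborane variant suited to s-trans cyclic enones; with the dienyl arm as the large group the (S)-catalyst should deliver hydride to give the (R)-carbinol, the centre that later relays chirality to C6.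

**Step 3**
Reactants: 5 (1R)-3-(prop-1-en-2-yl)cyclohex-2-en-1-ol; 6 isobutyryl chloride
Product: 7 (1R)-3-(prop-1-en-2-yl)cyclohex-2-en-1-yl 2-methylpropanoate
Conditions: Et3N, DMAP (cat.), CH2Cl2, 0 °C
Reagents that add atoms: none
Why: DMAP-catalysed acylation under basic conditions, which avoids the acid that would ionize the dienyl carbinol; the stereocentre is not touched.

**Step 4**
Reactants: 7 (1R)-3-(prop-1-en-2-yl)cyclohex-2-en-1-yl 2-methylpropanoate
Product: 10 2-methyl-2-[(1S)-1-(prop-1-en-2-yl)cyclohex-2-en-1-yl]propanoic acid, via silyl ketene acetal 8 (not isolated), via trimethylsilyl ester 9 (not isolated)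
Conditions: LiN(iPr)2, THF, −78 °C; Me3SiCl, −78 °C to 65 °C; aq. NaOH, then citric acid to pH 4, 0 °C
Reagents that add atoms: chlorotrimethylsilane, C[Si](C)(C)Cl (silicon present in intermediates 8 and 9 only)
Why: Ireland–Claisen rearrangement; the ketene acetal has two identical α-methyl groups, so its geometry is irrelevant, and in a cyclohexenyl ester the new C5–C6 bond can form only on the face from which the C–O bond leaves, so C6 is set (S) by complete 1,3-chirality transfer. The mild acidification is chosen to keep the acid from lactonizing onto the isopropenyl group.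

**Step 5**
Reactants: 10 2-methyl-2-[(1S)-1-(prop-1-en-2-yl)cyclohex-2-en-1-yl]propanoic acid
Product: 12 1-diazo-3-methyl-3-[(1S)-1-(prop-1-en-2-yl)cyclohex-2-en-1-yl]butan-2-one, via acid chloride 11 (not isolated)
Conditions: 1-chloro-N,N,2-trimethylprop-1-en-1-amine, CH2Cl2, 0 °C to rt; then CH2N2 (3 equiv), Et2O, 0 °C
Reagents that add atoms: diazomethane, C=[N+]=[N-]; 1-chloro-N,N,2-trimethylprop-1-en-1-amine, CC(C)=C(Cl)N(C)C (chlorine present in intermediate 11 only)
Why: First half of an Arndt–Eistert homologation; the chloroenamine makes the acid chloride without free HCl, which would add the acid across the isopropenyl group, and the acid chloride has no α-hydrogen, so it can only acylate diazomethane.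

**Step 6**
Reactants: 12 1-diazo-3-methyl-3-[(1S)-1-(prop-1-en-2-yl)cyclohex-2-en-1-yl]butan-2-one
Product: 14 methyl 3-methyl-3-[(1S)-1-(prop-1-en-2-yl)cyclohex-2-en-1-yl]butanoate, via ketene 13 (not isolated)
Conditions: hν (365 nm), MeOH, rt
Reagents that add atoms: methanol, CO
Why: Photochemical Wolff rearrangement; the tertiary carbon C5 migrates to the carbene carbon and methanol traps the ketene, which inserts C4 between C5 and the carboxyl carbon (now C3); the isolated alkenes do not absorb at this wavelength.

**Step 7**
Reactants: 14 methyl 3-methyl-3-[(1S)-1-(prop-1-en-2-yl)cyclohex-2-en-1-yl]butanoate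
Product: 15 methyl 3-methyl-3-[(1S)-4-oxo-1-(prop-1-en-2-yl)cyclohex-2-en-1-yl]butanoate
Conditions: Rh2(cap)4 (dirhodium tetracaprolactamate, 1 mol%), t-BuOOH, K2CO3, CH2Cl2, rt
Reagents that add atoms: tert-butyl hydroperoxide, CC(C)(C)OO
Why: Allylic C–H oxidation by tert-butylperoxyl radicals; C9 is the only secondary allylic position (C6 is quaternary and the isopropenyl group has only primary hydrogens), and oxygen is taken up at the unhindered end of the allyl radical, giving the 4,4-disubstituted cyclohexenone.

**Step 8**
Reactants: 15 methyl 3-methyl-3-[(1S)-4-oxo-1-(prop-1-en-2-yl)cyclohex-2-en-1-yl]butanoate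
Product: 16 methyl 3-methyl-3-[(1S)-1-(prop-1-en-2-yl)-4-(triethylsilyloxy)cyclohex-3-en-1-yl]butanoate
Conditions: Et3SiH, RhCl(PPh3)3 (1 mol%), THF, 50 °C
Reagents that add atoms: triethylsilane, CC[SiH](CC)CC
Why: Rhodium-catalysed 1,4-hydrosilylation of an enone with a monohydrosilane; the enol double bond can only lie at C9=C10, so the later chlorination site is fixed, and the 1,1-disubstituted alkene and the ester react far more slowly.

**Step 9**
Reactants: 16 methyl 3-methyl-3-[(1S)-1-(prop-1-en-2-yl)-4-(triethylsilyloxy)cyclohex-3-en-1-yl]butanoate
Product: 17 methyl 3-[(1S,3S)-3-chloro-4-oxo-1-(prop-1-en-2-yl)cyclohexyl]-3-methylbutanoate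
Conditions: N-chlorosuccinimide, NaHCO3, THF, −20 to 0 °C; then Et3N (cat.), CH2Cl2, rt
Reagents that add atoms: N-chlorosuccinimide, O=C1CCC(=O)N1Cl
Why: Electrophilic chlorination of a silyl enol ether, which is far more nucleophilic than the isopropenyl group. The kinetic attack may give both C10 epimers, so the mixture is equilibrated through the enol: with the bulky C5 substituent equatorial and the isopropenyl group axial on ring B, the isomer with equatorial chlorine (trans to isopropenyl, cis to C5) avoids a syn-diaxial contact and should dominate.

**Step 10**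
Reactants: 17 methyl 3-[(1S,3S)-3-chloro-4-oxo-1-(prop-1-en-2-yl)cyclohexyl]-3-methylbutanoate
Product: 18 methyl 3-[(1S,3S,4R)-3-chloro-4-hydroxy-4-methyl-1-(prop-1-en-2-yl)cyclohexyl]-3-methylbutanoate
Conditions: MeTi(OiPr)3 (from MeLi and ClTi(OiPr)3), Et2O, −30 °C to rt
Reagents that add atoms: methyltitanium triisopropoxide, C[Ti](OC(C)C)(OC(C)C)OC(C)C
Why: Carbonyl addition of a non-basic methyltitanium reagent that leaves the ester and the chloride alone and prefers the equatorial trajectory; methyl should enter trans to the equatorial chlorine and leave the C9 hydroxyl axial and cis to chlorine, the same sense as the classical cis chlorohydrins from methyl-metal additions to 2-chlorocyclohexanones.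

**Step 11**
Reactants: 18 methyl 3-[(1S,3S,4R)-3-chloro-4-hydroxy-4-methyl-1-(prop-1-en-2-yl)cyclohexyl]-3-methylbutanoate
Product: 19 methyl 3-[(1S,3S,4R)-3-chloro-4-methyl-1-(prop-1-en-2-yl)-4-(triethylsilyloxy)cyclohexyl]-3-methylbutanoate
Conditions: Et3SiOTf, 2,6-lutidine, CH2Cl2, 0 °C to rt
Reagents that add atoms: triethylsilyl trifluoromethanesulfonate, CC[Si](CC)(CC)OS(=O)(=O)C(F)(F)F
Why: Silylation of a hindered tertiary alcohol needs the silyl triflate; the ether keeps the C9 oxygen from binding the aluminium reagents of steps 12 and 14.

**Step 12**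
Reactants: 19 methyl 3-[(1S,3S,4R)-3-chloro-4-methyl-1-(prop-1-en-2-yl)-4-(triethylsilyloxy)cyclohexyl]-3-methylbutanoate
Product: 20 3-[(1S,3S,4R)-3-chloro-4-methyl-1-(prop-1-en-2-yl)-4-(triethylsilyloxy)cyclohexyl]-3-methylbutanal
Conditions: iBu2AlH, CH2Cl2, −78 °C; aq. potassium sodium tartrate KNaC4H4O6
Reagents that add atoms: none
Why: Partial reduction of an ester; the aluminium hemiacetal of this ester with a quaternary β-carbon should persist at −78 °C and release the aldehyde only on work-up, and the chloride and silyl ether are inert.

**Step 13**
Reactants: 20 3-[(1S,3S,4R)-3-chloro-4-methyl-1-(prop-1-en-2-yl)-4-(triethylsilyloxy)cyclohexyl]-3-methylbutanal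
Product: 21 (2S)-2-bromo-3-[(1S,3S,4R)-3-chloro-4-methyl-1-(prop-1-en-2-yl)-4-(triethylsilyloxy)cyclohexyl]-3-methylbutanal
Conditions: (2R,5R)-2,5-diphenylpyrrolidine (20 mol%), 4,4-dibromo-2,6-di-tert-butylcyclohexa-2,5-dienone, PhCO2H (20 mol%), H2O, CH2Cl2/pentane, −40 °C; used crude
Reagents that add atoms: 4,4-dibromo-2,6-di-tert-butylcyclohexa-2,5-dienone, O=C1C(C(C)(C)C)=CC(Br)(Br)C=C1C(C)(C)C
Why: Enamine-catalysed α-bromination of an aldehyde; the phenyl group next to the enamine carbon shields one face of the E-enamine, so bromine should enter from the other face and set C4 as (S), and C4 is the only α-position. The product is taken on cold and unpurified because α-bromoaldehydes epimerize through the enol.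

**Step 14**
Reactants: 21 (2S)-2-bromo-3-[(1S,3S,4R)-3-chloro-4-methyl-1-(prop-1-en-2-yl)-4-(triethylsilyloxy)cyclohexyl]-3-methylbutanal
Product: 22 (2S,3R,6S,8S,9R)-2-bromo-8-chloro-1,1,9-trimethyl-5-methylidene-9-(triethylsilyloxy)spiro[5.5]undecan-3-ol
Conditions: Me2AlCl (2 equiv), CH2Cl2, −78 to −20 °C
Reagents that add atoms: none
Why: Me2AlCl binds the aldehyde oxygen of 21, C2 (the CH2 terminus of the isopropenyl group) attacks C3, and a hydrogen of the isopropenyl methyl group passes to oxygen in a concerted but asynchronous six-electron process in which C2–C3 bonding leads; the resulting alcohol–aluminium complex loses methane, which removes the proton that could otherwise isomerize the new double bond. The closest known reaction type is the alkylaluminium-halide-promoted type 2 intramolecular carbonyl-ene cyclization of 5-methylhex-5-enals to 3-methylenecyclohexanols, and an α-halogen makes the aldehyde a better enophile. Ring A closes in a six-membered mode that is exo at the carbonyl carbon with both alkene carbons inside the new ring, as a chair embedded in a bicyclo[3.3.1]-like array shared with the ene transition state, which obliges the oxygen to be axial on the forming ring. The one new stereocentre, C3, is controlled by C4: in the chair with bromine equatorial the C4–Br bond is antiperiplanar to the forming C2–C3 bond (polar Felkin–Anh arrangement) and C7, not bromine, takes the axial site at the spiro end, so axial oxygen and equatorial bromine come out cis. The other chair would give the trans isomer with the C=O and C–Br dipoles opposed, but it puts bromine syn-diaxial to C11 of ring B and is expected to lose. The step needs diastereoselectivity at C3, ene closure ahead of methyl transfer from aluminium, and loss of a methyl hydrogen in preference to a C2 hydrogen; the fully substituted C5 and C6 hold aldehyde and alkene together and speed the closure, and the intramolecular hydrogen transfer to the axial oxygen fixes the double bond in the exocyclic position. The weak point is that the axial oxygen is syn-diaxial to one C5 methyl group in either chair.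

**Step 15**
Reactants: 22 (2S,3R,6S,8S,9R)-2-bromo-8-chloro-1,1,9-trimethyl-5-methylidene-9-(triethylsilyloxy)spiro[5.5]undecan-3-ol
Product: 23 (2S,3R,6S,8S,9R)-2-bromo-8-chloro-1,1,9-trimethyl-5-methylidenespiro[5.5]undecane-3,9-diol
Conditions: HF·pyridine, pyridine, THF, 0 °C to rt
Reagents that add atoms: none
Why: Fluoride cleavage of the Si–O bond under buffered, non-basic conditions, so that neither halohydrin rearranges and the exocyclic alkene is not protonated; no stereocentre is touched.

## Compound list

1 | 3-ethoxycyclohex-2-en-1-one | CCOC1=CC(=O)CCC1 | starting material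
2 | isopropenylmagnesium bromide | CC(=C)[Mg]Br | starting material
3 | bromomagnesium 3-ethoxy-1-(prop-1-en-2-yl)cyclohex-2-en-1-olate (racemic) | CCOC1=CC(O[Mg]Br)(C(C)=C)CCC1 | intermediate
4 | 3-(prop-1-en-2-yl)cyclohex-2-en-1-one | CC(=C)C1=CC(=O)CCC1 | intermediate
5 | (1R)-3-(prop-1-en-2-yl)cyclohex-2-en-1-ol | CC(=C)C1=C[C@H](O)CCC1 | intermediate
6 | isobutyryl chloride (2-methylpropanoyl chloride) | CC(C)C(=O)Cl | starting material
7 | (1R)-3-(prop-1-en-2-yl)cyclohex-2-en-1-yl 2-methylpropanoate | CC(=C)C1=C[C@H](OC(=O)C(C)C)CCC1 | intermediate
8 | trimethylsilyl ketene acetal of 7 (O-silyl, O-[(1R)-3-(prop-1-en-2-yl)cyclohex-2-en-1-yl] acetal of dimethylketene) | CC(=C)C1=C[C@H](OC(O[Si](C)(C)C)=C(C)C)CCC1 | intermediate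
9 | trimethylsilyl 2-methyl-2-[(1S)-1-(prop-1-en-2-yl)cyclohex-2-en-1-yl]propanoate | C=C(C)[C@]1(C(C)(C)C(=O)O[Si](C)(C)C)CCCC=C1 | intermediate
10 | 2-methyl-2-[(1S)-1-(prop-1-en-2-yl)cyclohex-2-en-1-yl]propanoic acid | C=C(C)[C@]1(C(C)(C)C(=O)O)CCCC=C1 | intermediate
11 | 2-methyl-2-[(1S)-1-(prop-1-en-2-yl)cyclohex-2-en-1-yl]propanoyl chloride | C=C(C)[C@]1(C(C)(C)C(=O)Cl)CCCC=C1 | intermediate
12 | 1-diazo-3-methyl-3-[(1S)-1-(prop-1-en-2-yl)cyclohex-2-en-1-yl]butan-2-one | C=C(C)[C@]1(C(C)(C)C(=O)C=[N+]=[N-])CCCC=C1 | intermediate
13 | 3-methyl-3-[(1S)-1-(prop-1-en-2-yl)cyclohex-2-en-1-yl]but-1-en-1-one (ketene) | C=C(C)[C@]1(C(C)(C)C=C=O)CCCC=C1 | intermediate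
14 | methyl 3-methyl-3-[(1S)-1-(prop-1-en-2-yl)cyclohex-2-en-1-yl]butanoate | C=C(C)[C@]1(C(C)(C)CC(=O)OC)CCCC=C1 | intermediate
15 | methyl 3-methyl-3-[(1S)-4-oxo-1-(prop-1-en-2-yl)cyclohex-2-en-1-yl]butanoate | C=C(C)[C@]1(C(C)(C)CC(=O)OC)CCC(=O)C=C1 | intermediate
16 | methyl 3-methyl-3-[(1S)-1-(prop-1-en-2-yl)-4-(triethylsilyloxy)cyclohex-3-en-1-yl]butanoate | C=C(C)[C@]1(C(C)(C)CC(=O)OC)CCC(O[Si](CC)(CC)CC)=CC1 | intermediate
17 | methyl 3-[(1S,3S)-3-chloro-4-oxo-1-(prop-1-en-2-yl)cyclohexyl]-3-methylbutanoate | C=C(C)[C@]1(C(C)(C)CC(=O)OC)CCC(=O)[C@@H](Cl)C1 | intermediate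
18 | methyl 3-[(1S,3S,4R)-3-chloro-4-hydroxy-4-methyl-1-(prop-1-en-2-yl)cyclohexyl]-3-methylbutanoate | C=C(C)[C@]1(C(C)(C)CC(=O)OC)CC[C@@](C)(O)[C@@H](Cl)C1 | intermediate
19 | methyl 3-[(1S,3S,4R)-3-chloro-4-methyl-1-(prop-1-en-2-yl)-4-(triethylsilyloxy)cyclohexyl]-3-methylbutanoate | C=C(C)[C@]1(C(C)(C)CC(=O)OC)CC[C@@](C)(O[Si](CC)(CC)CC)[C@@H](Cl)C1 | intermediate
20 | 3-[(1S,3S,4R)-3-chloro-4-methyl-1-(prop-1-en-2-yl)-4-(triethylsilyloxy)cyclohexyl]-3-methylbutanal | C=C(C)[C@]1(C(C)(C)CC=O)CC[C@@](C)(O[Si](CC)(CC)CC)[C@@H](Cl)C1 | intermediate
21 | (2S)-2-bromo-3-[(1S,3S,4R)-3-chloro-4-methyl-1-(prop-1-en-2-yl)-4-(triethylsilyloxy)cyclohexyl]-3-methylbutanal | C=C(C)[C@]1(C(C)(C)[C@H](Br)C=O)CC[C@@](C)(O[Si](CC)(CC)CC)[C@@H](Cl)C1 | intermediate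
22 | (2S,3R,6S,8S,9R)-2-bromo-8-chloro-1,1,9-trimethyl-5-methylidene-9-(triethylsilyloxy)spiro[5.5]undecan-3-ol | C=C1C[C@@H](O)[C@@H](Br)C(C)(C)[C@]12CC[C@@](C)(O[Si](CC)(CC)CC)[C@@H](Cl)C2 | intermediate
23 | (2S,3R,6S,8S,9R)-2-bromo-8-chloro-1,1,9-trimethyl-5-methylidenespiro[5.5]undecane-3,9-diol | C=C1C[C@@H](O)[C@@H](Br)C(C)(C)[C@]12CC[C@@](C)(O)[C@@H](Cl)C2 | target

## Step count and least certain steps

Total step count: 15. Longest linear sequence: 15 steps from 1 (2 and 6 are commercial reagents that enter at steps 1 and 3).

**Step 14 (key step).**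
- Risk: the closure may follow a looser, stepwise course in which the aluminium-bound oxygen sits equatorial to escape the syn-diaxial contact with the axial C5 methyl group. C3 would then form with the hydroxyl trans to bromine. A slow closure would also let methyl transfer from aluminium to the aldehyde compete.
- Fallback: it sets out from 21 and comes back at 22. The cyclization mixture, containing 22 and its C3 epimer (2S,3S,6S,8S,9R)-2-bromo-8-chloro-1,1,9-trimethyl-5-methylidene-9-(triethylsilyloxy)spiro[5.5]undecan-3-ol F1, is oxidized with Dess–Martin periodinane and NaHCO3 in CH2Cl2 to the bromoketone (2S,6S,8S,9R)-2-bromo-8-chloro-1,1,9-trimethyl-5-methylidene-9-(triethylsilyloxy)spiro[5.5]undecan-3-one F2. This is reduced with iBu2AlH in toluene at −78 °C. The axial C5 methyl group blocks the axial trajectory at C3, so hydride should enter equatorially and leave the hydroxyl axial and cis to the equatorial bromine, which is 22.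

**Step 13.**
- Risk: facial selection at C4 may be poor, because the enamine carbon is neopentyl and the C6 stereocentre may oppose the catalyst. The product may also epimerize through its enol during handling.
- Fallback: it sets out from 19 and comes back at 21. Ester 19 is deprotonated with LiN(iPr)2 in THF at −78 °C to the lithium enolate of ester 19 F3, which is brominated with 1,2-dibromo-1,1,2,2-tetrachloroethane. This gives the configurationally stable methyl (2S)-2-bromo-3-[(1S,3S,4R)-3-chloro-4-methyl-1-(prop-1-en-2-yl)-4-(triethylsilyloxy)cyclohexyl]-3-methylbutanoate F4 together with its (2R)-epimer F5. The two are separated by chromatography, and F5 is re-equilibrated by bromide exchange with LiBr in acetone and separated again. Reduction of F4 with iBu2AlH in CH2Cl2 at −78 °C gives 21.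

**Step 2.**
- Risk: enantioface discrimination may be incomplete, because ketone 4 has no α-substituent and the two flanks of the carbonyl group differ little in size. Any loss is carried through the rearrangement to C6.
- Fallback: it sets out from 4 and comes back at 5. Reduction with NaBH4 and CeCl3·7H2O in MeOH gives racemic 3-(prop-1-en-2-yl)cyclohex-2-en-1-ol F6. Candida antarctica lipase B with vinyl acetate in hexane should, by the usual empirical rule with the substituted alkene arm as the large group, acylate the (R)-enantiomer to (1R)-3-(prop-1-en-2-yl)cyclohex-2-en-1-yl acetate F7 and leave (1S)-3-(prop-1-en-2-yl)cyclohex-2-en-1-ol F8. After separation, methanolysis of F7 with K2CO3 in MeOH gives 5. F8 is oxidized with MnO2 back to 4 and recycled.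

**Step 6 (with step 5).**
- Risk: the carbene or ketene stage may be diverted into cyclopropanation of the nearby alkenes or O–H insertion into methanol instead of the 1,2-shift. The very hindered acid chloride may also acylate diazomethane slowly.
- Fallback: it sets out from 10 and comes back at 14. Reduction with LiAlH4 in Et2O gives 2-methyl-2-[(1S)-1-(prop-1-en-2-yl)cyclohex-2-en-1-yl]propan-1-ol F9. Dess–Martin periodinane gives 2-methyl-2-[(1S)-1-(prop-1-en-2-yl)cyclohex-2-en-1-yl]propanal F10. Wittig reaction with Ph3P=CHOMe (from the phosphonium chloride and KOtBu, THF) gives the methyl enol ether (1S)-1-(4-methoxy-2-methylbut-3-en-2-yl)-1-(prop-1-en-2-yl)cyclohex-2-ene F11. Oxidation of the enol ether with pyridinium chlorochromate C5H5NH[CrO3Cl] in CH2Cl2 gives ester 14 directly. This avoids the acidic hydrolysis under which the freed aldehyde could close onto the isopropenyl group.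

## Further compounds

F1 | step 14 | (2S,3S,6S,8S,9R)-2-bromo-8-chloro-1,1,9-trimethyl-5-methylidene-9-(triethylsilyloxy)spiro[5.5]undecan-3-ol (C3 epimer of 22) | C=C1C[C@H](O)[C@@H](Br)C(C)(C)[C@]12CC[C@@](C)(O[Si](CC)(CC)CC)[C@@H](Cl)C2
F2 | step 14 | (2S,6S,8S,9R)-2-bromo-8-chloro-1,1,9-trimethyl-5-methylidene-9-(triethylsilyloxy)spiro[5.5]undecan-3-one | C=C1CC(=O)[C@@H](Br)C(C)(C)[C@]12CC[C@@](C)(O[Si](CC)(CC)CC)[C@@H](Cl)C2
F3 | step 13 | lithium enolate of ester 19 | C=C(C)[C@]1(C(C)(C)C=C(O[Li])OC)CC[C@@](C)(O[Si](CC)(CC)CC)[C@@H](Cl)C1
F4 | step 13 | methyl (2S)-2-bromo-3-[(1S,3S,4R)-3-chloro-4-methyl-1-(prop-1-en-2-yl)-4-(triethylsilyloxy)cyclohexyl]-3-methylbutanoate | C=C(C)[C@]1(C(C)(C)[C@H](Br)C(=O)OC)CC[C@@](C)(O[Si](CC)(CC)CC)[C@@H](Cl)C1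
F5 | step 13 | methyl (2R)-2-bromo-3-[(1S,3S,4R)-3-chloro-4-methyl-1-(prop-1-en-2-yl)-4-(triethylsilyloxy)cyclohexyl]-3-methylbutanoate | C=C(C)[C@]1(C(C)(C)[C@@H](Br)C(=O)OC)CC[C@@](C)(O[Si](CC)(CC)CC)[C@@H](Cl)C1
F6 | step 2 | racemic 3-(prop-1-en-2-yl)cyclohex-2-en-1-ol | CC(=C)C1=CC(O)CCC1
F7 | step 2 | (1R)-3-(prop-1-en-2-yl)cyclohex-2-en-1-yl acetate | CC(=C)C1=C[C@H](OC(C)=O)CCC1
F8 | step 2 | (1S)-3-(prop-1-en-2-yl)cyclohex-2-en-1-ol | CC(=C)C1=C[C@@H](O)CCC1
F9 | step 6 | 2-methyl-2-[(1S)-1-(prop-1-en-2-yl)cyclohex-2-en-1-yl]propan-1-ol | C=C(C)[C@]1(C(C)(C)CO)CCCC=C1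
F10 | step 6 | 2-methyl-2-[(1S)-1-(prop-1-en-2-yl)cyclohex-2-en-1-yl]propanal | C=C(C)[C@]1(C(C)(C)C=O)CCCC=C1
F11 | step 6 | (1S)-1-(4-methoxy-2-methylbut-3-en-2-yl)-1-(prop-1-en-2-yl)cyclohex-2-ene (E/Z mixture) | C=C(C)[C@]1(C(C)(C)C=COC)CCCC=C1
A1 | alternative 1 | 4-(2-methylbut-3-en-2-yl)-4-(prop-1-en-2-yl)heptanedial | C=C(C)C(CCC=O)(CCC=O)C(C)(C)C=C
A2 | alternative 1 | trans-2-hydroxy-5-(2-methylbut-3-en-2-yl)-5-(prop-1-en-2-yl)cyclohexane-1-carbaldehyde (ring B hydroxy aldehyde with C6 set) | C=C(C)[C@]1(C(C)(C)C=C)CC[C@H](O)[C@@H](C=O)C1
A3 | alternative 2 | vicinal bromochloride carrying the cyclohexylidene allylsilane: 8-[4-bromo-3-(tert-butyldimethylsilyloxy)-5-chloro-5-methyl-1-(trimethylsilyl)hexan-2-ylidene]-1,4-dioxaspiro[4.5]decane | C[Si](C)(C)CC(C[C@@H](O[Si](C)(C)C(C)(C)C)[C@@H](Br)C(C)(C)Cl)=C1CCC2(CC1)OCCO2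
A4 | alternative 2 | spiro bromide with complete ring A and ring B ethylene ketal | C=C1C[C@@H](O[Si](C)(C)C(C)(C)C)[C@@H](Br)C(C)(C)C12CCC3(CC2)OCCO3
A5 | alternative 3 | (R)-linalool | CC(C)=CCC[C@@](C)(O)C=C
A6 | alternative 3 | acyclic tertiary α-chloroketone, 3-chloro-3-(2-methylbut-3-en-2-yl)-6-methyl-6-(triethylsilyloxy)oct-7-en-2-one (mixture at the chlorine-bearing carbon) | CC(=O)C(Cl)(C(C)(C)C=C)CC[C@@](C)(O[Si](CC)(CC)CC)C=C
A7 | alternative 3 | ring B chloride bearing acetyl and 1,1-dimethylallyl groups | CC(=O)[C@]1(C(C)(C)C=C)CC[C@@](C)(O[Si](CC)(CC)CC)[C@@H](Cl)C1
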